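Its constants were set for the occasion; the run is a simulation.

A closed, stirred vessel at constant volume takes substrate, and the flasks differ in the reagent charged. I want the share of double product at the end among double product, side product A and side product B, each counted by the substrate in it.

| flask | substrate | reagent | time |
|---|---|---|---|
| alder | 0.031 M | 0.0600 equiv | 3.0 h |
| elm | 0.031 M | 0.150 equiv | 3.0 h |
| maple | 0.031 M | 0.500 equiv | 3.0 h |
| birch | 0.031 M | 1.50 equiv | 3.0 h |
| oak | 0.031 M | 5.00 equiv | 3.0 h |

    substrate + reagent → mono adduct + by-product (k1 = 11 M⁻¹ h⁻¹)
    reagent + mono adduct → double product + by-product (k2 = 10 M⁻¹ h⁻¹)
    crystals ⇌ by-product, rate k3*(cs3 - [by-product]) while solid is left; crystals form when [by-product] > cs3 (cs3 = 21 mM, k3 = 43 h⁻¹)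
    double product + by-product → side product A (k4 = 6.4 M⁻¹ h⁻¹)
    substrate + double product → side product B (k5 = 18 M⁻¹ h⁻¹)

- a species is counted by the substrate in it: one side product B counts as two
- amounts and yields of by-product count crystals too
- given per volume of solution although it is solid: crystals
- "hardly changes" means that all values lie within two and a half points (for a concentration: within two and a half percent of the largest)
- run time (alder): 3.0 h

- share of double product in all that became double product or side product A or side product B for alder, elm, maple, birch, oak, in this order
- how the row runs (rises all the way / hardly changes / rises, then falls / falls all the way / falls, then rises)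

I can reckon the two lean flasks, alder and elm, by hand. With reagent charges of 0.0600 equiv and 0.150 equiv, I hold c(substrate) at 0.031 M. Then reagent decays pseudo-first-order at a = 0.341 h⁻¹, and step two takes less of it, because even in elm, with all the reagent turned into mono adduct, its rate per reagent is 0.0465 h⁻¹. Double product is captured by substrate at b = 0.558 h⁻¹, whereas by-product, with all of elm's reagent turned over, takes it at 0.0298 h⁻¹.

Mono adduct grows as reagent falls, so double product forms at a rate proportional to exp(−at) − exp(−two·at), and the square of the charge stands in front of that. Integrating this rate, with each portion decaying at b until the end of the run, gives the surviving fraction f = 53.7%. In this reckoning the reagent charge cancels. Each captured double product counts as two in side product B, so the lean-flask share, the part of the count still standing as double product when capture by substrate is the only loss, is S = f/(two − f) = 36.7%. My reckoning gives this one value for both lean flasks and stops there.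

The forecast gives 38%, 39%, 43%, 53% and 60%, so that the row rises all the way, holding that at low equivalents “substrate stays high and eats most of the slowly formed double product”.

The simulation gives 37.2%, 38.0%, 41.1%, 49.5% and 66.9%: the row rises all the way, as the forecast said, and oak stands 6.9 percentage points above it.

Alder stands 0.5 points above S, and elm, with 2.50 times alder's reagent, stands 1.3 points above it. In alder at 3.00 h, step one uses reagent 29 times as fast as step two. Alder then holds mono adduct at 3.71% of the substrate charged, against double product at 0.0355%.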